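The reading time is 8.0 min. By then the earlier runs hold little starting material, 3.8 % in west and 0.6 % in south-east, so we reckon as if the first step were over and ask what partner is left for making target.

| flask | starting material | partner | capture agent | remark | time |
|---|---|---|---|---|---|
| west | 0.25 M | 0.39 M | 5 mM | run made earlier |  |
| north-west | 0.25 M | 0.54 M | 5 mM | run made earlier |  |
| south-east | 0.25 M | 1.1 M | 5 mM | run made earlier |  |
| south | 0.25 M | 1 M | 1.9 mM | run made earlier |  |
| teal | 0.060 M | 0.500 M | 2.50 mM |  | 8.0 min |
| grey | 0.25 M | 1.00 M | 5.00 mM |  | 8.0 min |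
| red | 1.0 M | 1.00 M | 1.50 mM |  | 8.0 min |
| blue | 0.060 M | 0.600 M | 1.20 mM |  | 8.0 min |
| ochre | 0.15 M | 0.300 M | 5.00 mM |  | 8.0 min |

| run | time / min | target / % | starting material / % |
|---|---|---|---|
| west | 0.667 | 0.3 | 56.9 |
| west | 2.00 | 3.3 | 26.5 |
| west | 4.00 | 5.4 | 12.5 |
| west | 6.00 | 9.0 | 7.6 |
| west | 8.00 | 9.9 | 3.8 |
| north-west | 0.667 | 4.0 | 47.2 |
| north-west | 2.00 | 6.4 | 13.6 |
| north-west | 4.00 | 13.9 | 4.3 |
| north-west | 6.00 | 16.6 | 1.7 |
| north-west | 8.00 | 17.7 | 0.3 |
| south-east | 0.667 | 6.0 | 22.7 |
| south-east | 2.00 | 21.7 | 0.4 |
| south-east | 4.00 | 31.8 | 1.0 |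
| south-east | 6.00 | 37.3 | 0.9 |
| south-east | 8.00 | 40.2 | 0.6 |
| south | 1.50 | 13.2 | 4.4 |
| south | 3.00 | 24.4 | 0.8 |
| south | 5.00 | 30.7 | 0 |
| south | 6.00 | 35.4 | 1.1 |
| south | 8.00 | 37.6 | 1.3 |

(each reading ± 1 percentage point)

- a reading or a percentage of target counts all its forms, free or not

- ranking by amount of target, in percent of the starting material charged, from high to low, at 8.0 min (teal / grey / red / blue / ochre)
- the same order at 1.5 min (teal / grey / red / blue / ochre)
- the amount of target, in percent of the starting material charged of the flask you put first, at 8.0 min
- the amount of target, in percent of the starting material charged of the flask you put last, at 8.0 min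

Our bench rule counts partner. Call s the spare partner: charged partner minus charged starting material. It is a count at the charge: what stays once each starting material has taken one partner. The equimolar charge, s of zero, is the zero of our scale.

West has s of 0.140 M and reads 9.9 % of target. South-east has s of 0.850 M and reads 40.2 %. Their difference in target over their difference in s is 0.427 M⁻¹, the fraction of the charge gained per molar of spare partner. We call it the yield gain g. North-west stayed out of this line, so it can test it: the line gives 16.3 % and the run reads 17.7 %.

Now the new flasks. Their s is 0.750 M for grey, 0.540 M for blue, 0.440 M for teal, 0.150 M for ochre and 0 M for red, and that is our order. For grey our line gives 35.9 %.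

The rule has a border, and a ratio finds it. Partner over starting material is 1.00 in red, lower than in any earlier run, west being the nearest at 1.56. So our 3.93 % for red is an extrapolation to the zero of the scale, not a reading of the line.

The forecast gives grey > blue > teal > ochre > red at 8.0 min and grey > blue > teal > red > ochre at 1.5 min, with 39 % for grey and 5 % for red. Its ground for red is that “Red has almost no free” partner. It agrees with our order and stands a little above our two numbers.

The flasks give grey > blue > teal > ochre > red at 8.0 min and grey > blue > teal > red > ochre at 1.5 min, with 37.2 % for grey and 7.58 % for red.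

    starting material + partner → intermediate A (k = 0.0414 M⁻¹ s⁻¹)
    intermediate A → intermediate B (k = 0.00235 s⁻¹)
    intermediate A ⇌ intermediate C (K = 22.5, k = 0.00143 s⁻¹)
    partner + intermediate A → target (k = 0.00356 M⁻¹ s⁻¹)
    partner + intermediate B ⇌ intermediate D (K = 1.90 M⁻¹, k = 0.0179 M⁻¹ s⁻¹)
    intermediate D → side product (k = 0.0166 s⁻¹)
    crystals ⇌ target, rate k7*(cs7 - [target]) while solid is left; crystals form when [target] > cs7 (solubility = 0.190 M, k = 0.176 s⁻¹)
    capture agent + intermediate B → trapped intermediate (k = 0.163 M⁻¹ s⁻¹)

Red holds 7.58 % against our 3.93 %, with partner down to 0.405 % of its charge and starting material at 12.2 %. At 8.00 min, red's partner is used 9.0 times as fast by starting material as by intermediate A on its way to target. The neighbour like red but charged with 0.40 M of starting material has s of 0.600 M, where the line with g gives 29.5 %, and that neighbour holds 30.4 % of target.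

The data are calculated for substances that don't exist, and the scatter is random.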